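## Retrosynthetic overview

1. The C11 p-coumarate is attached last, by regioselective acylation of the C6,C11-diol 10 with phenol-silylated p-coumaric acid 13.
2. The oxolane C10–O bond and the C11–OH are formed together by an anodically driven, osmium-catalysed oxidative cyclisation of ene-diol 9 (cis ring, threo C10/C11).
3. The C7–C8 bond comes from chelation-controlled addition of (E)-pent-3-enylmagnesium bromide 8 to α-hydroxy aldehyde 6, which sets C7.
4. The dihydropyranone comes from 2-deoxy-L-ribose 1 by Wittig olefination and photochemical E→Z isomerisation–lactonisation; C5 and C6 are the sugar's C3 and C4.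
5. Ring order: lactone first (step 2), oxolane second (step 5).

Chain numbering used below: C1 is the lactone carbonyl and C12 the methyl group; the target is 5R,6S,7R,10S,11S.

Assumption: 2-deoxy-L-ribose (made on scale from L-arabinose; drawn as its open-chain aldehyde) and (E)-5-bromopent-2-ene of at least 98% E purity are bought.

## Route

Step 1
Reactants: 1 2-deoxy-L-ribose; 2 ethyl (triphenylphosphoranylidene)acetate
Product: 3 ethyl (2E,5R,6S)-5,6,7-trihydroxyhept-2-enoate
Conditions: 2 (1.3 equiv), PhCO2H (5 mol%), THF, 65 °C, 6 h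
Reagents that add atoms: none
Why: Wittig olefination of the aldehyde in equilibrium with the lactol; the stabilised ylide gives the E-enoate under neutral conditions (no oxa-Michael closure), and C5 and C6 are carried over untouched from the sugar.

Step 2
Reactants: 3 ethyl (2E,5R,6S)-5,6,7-trihydroxyhept-2-enoate
Product: 5 (6R)-6-[(1S)-1,2-dihydroxyethyl]-5,6-dihydro-2H-pyran-2-one, via Z-enoate triol 4 (not isolated)
Conditions: hν (254 nm, quartz), MeCN, 20 °C; then PPTS (5 mol%), 40 °C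
Reagents that add atoms: none
Why: Photochemical E/Z isomerisation–lactonisation; the Z-ester is drained from the photostationary mixture by ring closure of the C5 hydroxyl (six-membered lactone favoured over seven or eight), with no stereocentre touched.

Step 3
Reactants: 5 (6R)-6-[(1S)-1,2-dihydroxyethyl]-5,6-dihydro-2H-pyran-2-one
Product: 6 (2R)-2-hydroxy-2-[(2R)-6-oxo-3,6-dihydro-2H-pyran-2-yl]acetaldehyde
Conditions: TEMPO (10 mol%), PhI(OAc)2 (1.1 equiv), CH2Cl2/MeCN, 0 to 20 °C; evaporated with toluene and used crude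
Reagents that add atoms: none
Why: Oxoammonium (TEMPO) oxidation is selective for the primary over the secondary hydroxyl and stops at the aldehyde in the absence of water; the acid-buffered medium avoids epimerisation at C6 and β-elimination.

Step 4
Reactants: 6 (2R)-2-hydroxy-2-[(2R)-6-oxo-3,6-dihydro-2H-pyran-2-yl]acetaldehyde; 7 (E)-5-bromopent-2-ene
Product: 9 (6R)-6-[(1S,2R,5E)-1,2-dihydroxyhept-5-en-1-yl]-5,6-dihydro-2H-pyran-2-one, via pentenyl Grignard 8 (not isolated)
Conditions: 7, Mg turnings, Et2O, 0 to 25 °C (gives 8, 2.3 equiv); then 6, THF/CH2Cl2, −78 °C, 1 h; AcOH/THF quench at −78 °C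
Reagents that add atoms: none
Why: Cram-chelate Grignard addition; the first equivalent forms the C6 magnesium alkoxide, which chelates the aldehyde so that the second adds anti to the lactone substituent to give the threo (7R) diol, while at −78 °C the aldehyde far outruns the lactone and the cold acidic quench prevents oxa-Michael closure.

Step 5
Reactants: 9 (6R)-6-[(1S,2R,5E)-1,2-dihydroxyhept-5-en-1-yl]-5,6-dihydro-2H-pyran-2-one
Product: 10 (6R)-6-[(S)-hydroxy{(2R,5S)-5-[(1S)-1-hydroxyethyl]oxolan-2-yl}methyl]-5,6-dihydro-2H-pyran-2-one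
Conditions: K2OsO2(OH)4 (5 mol%), TFA (3 equiv), LiClO4 (0.1 M), acetone/H2O 9:1, graphite-felt anode, Pt cathode, divided cell, +0.8 V vs Ag/AgCl, 2.2 F/mol, 25 °C
Reagents that add atoms: water, O
Why: Proposed new method: the C6/C7 diol condenses with K2OsO2(OH)4 to a hexavalent osmium dioxo glycolate, whose acid-promoted intramolecular syn [3+2] addition to the E-alkene makes the C7 oxygen the ring oxygen through a bicyclic transition state, so the ring is 2,5-cis (C10 S from C7 R) and suprafacial addition gives threo C10/C11 (C11 S); the resulting tetravalent osmium ester is reoxidised to hexavalent osmium at the anode (potential held below formation of octavalent osmium and below alkene oxidation) and hydrolysed while protons give H2 at the cathode; the closest known reactions are the osmium-catalysed oxidative cyclisation of 1,2-diols onto alkenes with amine N-oxide reoxidants and anodically turned-over osmium dihydroxylation.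

Step 6
Reactants: 11 (E)-4-hydroxycinnamic acid (p-coumaric acid)
Product: 13 (E)-3-[4-(tert-butyldimethylsilyloxy)phenyl]prop-2-enoic acid, via bis-silyl coumarate 12 (not isolated)
Conditions: TBSCl (2.3 equiv), imidazole (5 equiv), DMF, 25 °C; then AcOH/THF/H2O 3:1:1, 25 °C, 1 h
Reagents that add atoms: tert-butyldimethylsilyl chloride, CC(C)(C)[Si](C)(C)Cl
Why: Exhaustive silylation followed by selective hydrolysis of the far more labile silyl ester leaves the aryl silyl ether, masking the phenol for the esterification.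

Step 7
Reactants: 10 (6R)-6-[(S)-hydroxy{(2R,5S)-5-[(1S)-1-hydroxyethyl]oxolan-2-yl}methyl]-5,6-dihydro-2H-pyran-2-one; 13 (E)-3-[4-(tert-butyldimethylsilyloxy)phenyl]prop-2-enoic acid
Product: 14 (1S)-1-[(2S,5R)-5-{(S)-hydroxy[(2R)-6-oxo-3,6-dihydro-2H-pyran-2-yl]methyl}oxolan-2-yl]ethyl (2E)-3-[4-(tert-butyldimethylsilyloxy)phenyl]prop-2-enoate
Conditions: 13 (1.05 equiv), DIC (1.1 equiv), DMAP (10 mol%), CH2Cl2, −20 to 0 °C
Reagents that add atoms: none
Why: Steglich esterification with retention at C11; the C11 methyl carbinol is less hindered and more nucleophilic than the C6 hydroxyl, which is flanked by two ring methines and deactivated by the β-acyloxy group, so monoacylation at C11 is expected.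

Step 8
Reactants: 14 (1S)-1-[(2S,5R)-5-{(S)-hydroxy[(2R)-6-oxo-3,6-dihydro-2H-pyran-2-yl]methyl}oxolan-2-yl]ethyl (2E)-3-[4-(tert-butyldimethylsilyloxy)phenyl]prop-2-enoate
Product: 15 (1S)-1-[(2S,5R)-5-{(S)-hydroxy[(2R)-6-oxo-3,6-dihydro-2H-pyran-2-yl]methyl}oxolan-2-yl]ethyl (2E)-3-(4-hydroxyphenyl)prop-2-enoate (CNP0417147.2)
Conditions: HF·pyridine, THF/pyridine, 0 °C, 1 h
Reagents that add atoms: none
Why: Fluoride cleavage of the aryl silyl ether under buffered, non-basic conditions leaves both esters and the Michael-acceptor lactone intact and avoids base-induced oxa-Michael closure of the C6 hydroxyl.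

## Compound list

1 | 2-deoxy-L-ribose (2-deoxy-L-erythro-pentose, open-chain form) | O=CC[C@@H](O)[C@@H](O)CO | starting material
2 | ethyl (triphenylphosphoranylidene)acetate | CCOC(=O)C=P(c1ccccc1)(c1ccccc1)c1ccccc1 | starting material
3 | ethyl (2E,5R,6S)-5,6,7-trihydroxyhept-2-enoate | CCOC(=O)/C=C/C[C@@H](O)[C@@H](O)CO | intermediate
4 | ethyl (2Z,5R,6S)-5,6,7-trihydroxyhept-2-enoate | CCOC(=O)/C=C\C[C@@H](O)[C@@H](O)CO | intermediate
5 | (6R)-6-[(1S)-1,2-dihydroxyethyl]-5,6-dihydro-2H-pyran-2-one | OC[C@H](O)[C@H]1CC=CC(=O)O1 | intermediate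
6 | (2R)-2-hydroxy-2-[(2R)-6-oxo-3,6-dihydro-2H-pyran-2-yl]acetaldehyde | O=C[C@H](O)[C@H]1CC=CC(=O)O1 | intermediate
7 | (E)-5-bromopent-2-ene | C/C=C/CCBr | starting material
8 | (E)-pent-3-en-1-ylmagnesium bromide | C/C=C/CC[Mg]Br | intermediate
9 | (6R)-6-[(1S,2R,5E)-1,2-dihydroxyhept-5-en-1-yl]-5,6-dihydro-2H-pyran-2-one | C/C=C/CC[C@@H](O)[C@H](O)[C@H]1CC=CC(=O)O1 | intermediate
10 | (6R)-6-[(S)-hydroxy{(2R,5S)-5-[(1S)-1-hydroxyethyl]oxolan-2-yl}methyl]-5,6-dihydro-2H-pyran-2-one | C[C@H](O)[C@@H]1CC[C@H]([C@H](O)[C@H]2CC=CC(=O)O2)O1 | intermediate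
11 | (E)-4-hydroxycinnamic acid (p-coumaric acid) | OC(=O)/C=C/c1ccc(O)cc1 | starting material
12 | tert-butyldimethylsilyl (E)-3-[4-(tert-butyldimethylsilyloxy)phenyl]prop-2-enoate | CC(C)(C)[Si](C)(C)OC(=O)/C=C/c1ccc(O[Si](C)(C)C(C)(C)C)cc1 | intermediate
13 | (E)-3-[4-(tert-butyldimethylsilyloxy)phenyl]prop-2-enoic acid | OC(=O)/C=C/c1ccc(O[Si](C)(C)C(C)(C)C)cc1 | intermediate
14 | (1S)-1-[(2S,5R)-5-{(S)-hydroxy[(2R)-6-oxo-3,6-dihydro-2H-pyran-2-yl]methyl}oxolan-2-yl]ethyl (2E)-3-[4-(tert-butyldimethylsilyloxy)phenyl]prop-2-enoate | C[C@H](OC(=O)/C=C/c1ccc(O[Si](C)(C)C(C)(C)C)cc1)[C@@H]1CC[C@H]([C@H](O)[C@H]2CC=CC(=O)O2)O1 | intermediate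
15 | (1S)-1-[(2S,5R)-5-{(S)-hydroxy[(2R)-6-oxo-3,6-dihydro-2H-pyran-2-yl]methyl}oxolan-2-yl]ethyl (2E)-3-(4-hydroxyphenyl)prop-2-enoate | C[C@H](OC(=O)/C=C/c1ccc(O)cc1)[C@@H]1CC[C@H]([C@H](O)[C@H]2CC=CC(=O)O2)O1 | target

## Step count and risks

Total step count: 8. Longest linear sequence: 7 (steps 1, 2, 3, 4, 5, 7, 8); step 6 is a one-step side branch.

The three steps most likely to fail:

Step 5 (the proposed new step). The anode may over-oxidise osmium to the octavalent state, which would simply dihydroxylate the C10=C11 alkene, or osmium may be lost from the anolyte. The fallback sets out from 9 and comes back at 10. It uses the established chemically driven oxidative cyclisation: K2OsO2(OH)4 (5 mol%), pyridine N-oxide (2 equiv), citric acid and Cu(OTf)2 in MeCN/H2O at 60 °C. A stoichiometric oxygen-atom donor in homogeneous solution replaces the electrode, with the same cis and threo outcome; no new compound is made.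

Step 4. The lactone aldehyde 6 is an α-hydroxy, β-acyloxy aldehyde. It may dimerise, eliminate the lactone carboxylate, or lose chemoselectivity against the lactone. The fallback sets out from 3 and comes back at 9, attaching the chain before the lactone exists. Ester 3 is oxidised at its primary hydroxyl (TEMPO, PhI(OAc)2, CH2Cl2) to ethyl (2E,5R,6R)-5,6-dihydroxy-7-oxohept-2-enoate F1. F1 takes up 8 (3.3 equiv, THF, −78 °C) under the same α-alkoxide chelation to give ethyl (2E,5R,6S,7R,10E)-5,6,7-trihydroxydodeca-2,10-dienoate F2. Irradiation at 254 nm in MeCN (the isolated alkene does not absorb) then passes through ethyl (2Z,5R,6S,7R,10E)-5,6,7-trihydroxydodeca-2,10-dienoate F3, which lactonises with a trace of PPTS to 9.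

Step 7. Acylation may not discriminate well enough between the C11 and C6 hydroxyls. The fallback sets out from 10 and comes back at 14 by a protect-and-release sequence:
- TBSCl/imidazole (DMF, 0 °C) silylates only the less hindered C11 hydroxyl, giving (6R)-6-[(S)-hydroxy{(2R,5S)-5-[(1S)-1-(tert-butyldimethylsilyloxy)ethyl]oxolan-2-yl}methyl]-5,6-dihydro-2H-pyran-2-one F4.
- 4-Methoxybenzyl trichloroacetimidate with catalytic La(OTf)3 caps C6–OH, giving (6R)-6-[(S)-(4-methoxybenzyloxy){(2R,5S)-5-[(1S)-1-(tert-butyldimethylsilyloxy)ethyl]oxolan-2-yl}methyl]-5,6-dihydro-2H-pyran-2-one F5.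
- HF·pyridine frees C11–OH, giving (6R)-6-[(S)-(4-methoxybenzyloxy){(2R,5S)-5-[(1S)-1-hydroxyethyl]oxolan-2-yl}methyl]-5,6-dihydro-2H-pyran-2-one F6.
- DIC/DMAP esterification with 13 gives (1S)-1-[(2S,5R)-5-{(S)-(4-methoxybenzyloxy)[(2R)-6-oxo-3,6-dihydro-2H-pyran-2-yl]methyl}oxolan-2-yl]ethyl (2E)-3-[4-(tert-butyldimethylsilyloxy)phenyl]prop-2-enoate F7.
- DDQ (CH2Cl2/pH 7 buffer) removes the 4-methoxybenzyl group to give 14.

## Further compounds

F1 | step 4 | ethyl (2E,5R,6R)-5,6-dihydroxy-7-oxohept-2-enoate | CCOC(=O)/C=C/C[C@@H](O)[C@@H](O)C=O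
F2 | step 4 | ethyl (2E,5R,6S,7R,10E)-5,6,7-trihydroxydodeca-2,10-dienoate | CCOC(=O)/C=C/C[C@@H](O)[C@@H](O)[C@H](O)CC/C=C/C
F3 | step 4 | ethyl (2Z,5R,6S,7R,10E)-5,6,7-trihydroxydodeca-2,10-dienoate | CCOC(=O)/C=C\C[C@@H](O)[C@@H](O)[C@H](O)CC/C=C/C
F0 | step 5 | none | none
F4 | step 7 | (6R)-6-[(S)-hydroxy{(2R,5S)-5-[(1S)-1-(tert-butyldimethylsilyloxy)ethyl]oxolan-2-yl}methyl]-5,6-dihydro-2H-pyran-2-one | C[C@H](O[Si](C)(C)C(C)(C)C)[C@@H]1CC[C@H]([C@H](O)[C@H]2CC=CC(=O)O2)O1
F5 | step 7 | (6R)-6-[(S)-(4-methoxybenzyloxy){(2R,5S)-5-[(1S)-1-(tert-butyldimethylsilyloxy)ethyl]oxolan-2-yl}methyl]-5,6-dihydro-2H-pyran-2-one | C[C@H](O[Si](C)(C)C(C)(C)C)[C@@H]1CC[C@H]([C@H](OCc3ccc(OC)cc3)[C@H]2CC=CC(=O)O2)O1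
F6 | step 7 | (6R)-6-[(S)-(4-methoxybenzyloxy){(2R,5S)-5-[(1S)-1-hydroxyethyl]oxolan-2-yl}methyl]-5,6-dihydro-2H-pyran-2-one | C[C@H](O)[C@@H]1CC[C@H]([C@H](OCc3ccc(OC)cc3)[C@H]2CC=CC(=O)O2)O1
F7 | step 7 | (1S)-1-[(2S,5R)-5-{(S)-(4-methoxybenzyloxy)[(2R)-6-oxo-3,6-dihydro-2H-pyran-2-yl]methyl}oxolan-2-yl]ethyl (2E)-3-[4-(tert-butyldimethylsilyloxy)phenyl]prop-2-enoate | C[C@H](OC(=O)/C=C/c1ccc(O[Si](C)(C)C(C)(C)C)cc1)[C@@H]1CC[C@H]([C@H](OCc3ccc(OC)cc3)[C@H]2CC=CC(=O)O2)O1
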